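Readings and results come from a simulation with constants of no real substance; noise was put on by code.

You cannot tell X from J in readings that show G and L, but L you can bound.

| flask | X | D | remark | time |
|---|---|---|---|---|
| red | 0.10 M | 0.028 M | run made earlier |  |
| grey | 0.10 M | 0.044 M | run made earlier |  |
| flask | 0.10 M | 0.0200 M |  | 50 h |

| run | time / h | G / % | L / % |
|---|---|---|---|
| red | 8.00 | 3 | 12 |
| red | 20.0 | 7 | 20 |
| red | 40.0 | 13 | 24 |
| red | 60.0 | 21 | 29 |
| grey | 5.00 | 0 | 13 |
| grey | 12.0 | 2 | 19 |
| grey | 25.0 | 6 | 36 |
| grey | 60.0 | 16 | 40 |

(readings scatter by 2 percentage points)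

- amount of G in the flask at 50 h, in percent of the X charged
- amount of L in the flask at 50 h, in percent of the X charged
- amount of J in the flask at 50 h, in percent of the X charged
- amount of X in the flask at 50 h, in percent of the X charged



L follows the D charged. At 60.0 h the red run reads 29% against a charged [D] over charged [X] of 28.0%, and the grey run reads 40% against 44.0%. So I read D as the limiting reagent for L, taken up one to one with X. For this flask, charged [D] over charged [X] is 20.0%, and that is the L ceiling. Red has the same [X], and the 50 h asked of this flask lies midway between red's last two readings, so I take the mean of their shares of red's ceiling: L comes to 18.9%. I put no figure on the split between X and J.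

The forecast says G 19%, L 19%, J 32%, X 30%, and of that split: “The split is poorly determined because the lag is weak against the scatter.”

The flask gives G 16.7%, L 18.1%, J 11.2%, X 54.1%. The forecast parts from it on J and X. L stands below the ceiling of 20.0%, and the same flask read at 192 h gives L 19.9%, about at that ceiling, with 0.28% of its D left.

    J ⇌ G (K = 3.50, k = 8.50 × 10⁻⁴ min⁻¹)
    X + D → L (k = 0.0110 M⁻¹ min⁻¹)
    X ⇌ J (K = 0.550, k = 1.70 × 10⁻⁴ min⁻¹)

In this flask at 50.0 h, J has a half-life of 14 h by its forward turning into G alone, shorter than the 68 h of X by its forward turning into J alone. J is then made 1.06 times as fast as it is used, each step taken net, and stands at 11.2%.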